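The reading to take at the end of this run is the electrophile left over, and you want half of its charge gone.

    acid set free + free base ⇌ salt of the base (K1 = 1200 M⁻¹, k1 = 0.82 M⁻¹ s⁻¹)
    electrophile + nucleophile → acid set free + target (k2 = 1.1 M⁻¹ s⁻¹)
    nucleophile + acid set free ⇌ protonated nucleophile, settled at all times (K3 = 5300 M⁻¹)
    electrophile + acid set free → side product (k4 = 0.26 M⁻¹ s⁻¹)
    nucleophile ⇌ dormant form (K5 = 18, k5 = 0.064 s⁻¹)

electrophile 0.22 M; protonated nucleophile 0.242 M; time 1.0 min

* the concentration of free base at which the part of the electrophile that has reacted at 1.0 min is just 50%, in M

Write E, N, P, H and B for electrophile, nucleophile, protonated nucleophile, acid set free and free base. You charge no N: it comes out of P, and the fast balance holds N·H at P/K3, so at the start N = H = 6.76 mM, less than P. E falls pseudo-first-order in N, so losing half of it in 1.0 min asks for a mean N of ln(2)/(k2·t1) = 10.5 mM. Call this the demand level; I set the k4 route aside here.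

Now freeze what moves slowly. N and H are small, so take a steady state for their difference: coupling narrows N − H at the rate 2·k2·E·N, since it removes N and makes H, dormancy narrows it at k5·N, and acid lost at H(k1·B + k4·E) widens it. With N·H = P/K3 this gives N² = (P/K3)(k1·B + k4·E)/(2·k2·E + k5), so N goes as the square root of P·B.

At mid-run I take E = 0.156 M. P loses one per E reacted and one per N gone dormant, so its mean is 0.167 M. Setting N to the demand level then asks for a mean B of 1.69 M. B loses two per E reacted and one per N gone dormant, so my charge is 1.82 M.

The forecast says 1.9 M, within 1.6 M to 2.3 M, which is above my figure, on the ground that “Base drains H, which frees N.”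

The simulation gives 1.78 M, and in that flask the half-life of free base by the forward salt-forming step alone at 0.389 min is 4.6 min, longer than the run, with 91.9% of the charged free base still free at 0.500 min. Halving P at that base charge scales the demand level by the square-root rule to 7.42 mM, which reckons 38.7% of the electrophile reacted, and that second flask gives 34.4% at 1.00 min.

The rate constants are made up, and the outcome is calculated.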